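**Retrosynthetic overview**
1. The target comes from a ring vinyl sulfone by exchange of the sulfonyl group for methyl (nickel-catalysed coupling with MeMgBr) and removal of three MOM ethers.
2. The vinyl sulfone comes from a one-pot (3+3) annulation of allyl phenyl sulfone (α-carbon first, then γ-carbon) with a (2S,3E)-3-(4-methylpent-3-enylidene)flavanone; this forms the cyclohexene bonds CH(prenyl)–C(sulfonyl)= and CH2–CH(aryl) in one operation.
3. Enabling feature: in the chroman-4-one, C3 carries the exocyclic C=C (its far carbon is a Michael acceptor) and is bonded to C2, whose ring oxygen O1 is a β-leaving group for the C3 enolate. The two carbons flanking the future aroyl-bearing carbon therefore become electrophilic one after the other, and opening of the pyranone ring (ring C) releases the 2-hydroxyaryl ketone of the target.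
4. The alkylidene flavanone comes from aldol condensation of a (2R)-flavanone with 4-methylpent-3-enal; the flavanone comes from rhodium-catalysed asymmetric 1,4-arylation of 5,7-bis(MOM)chromone, the only stereocentre set by a catalyst, from which the three of the target are relayed.
5. Ring order: the benzopyranone is bought, the cyclohexene is the only ring built (key step), and the pyranone ring is cleaved in that same step.

Key step: step 6

Remark (assumption): the antipode of the chiral ligand in step 2 (and of VANOL in the first fallback) is taken to be the one that gives the configuration drawn; compounds 1, 3, 5 and 11 are taken as commercial. The target is (1R,2S,6R): aroyl trans to aryl and cis to prenyl.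

**Step 1**
Reactants: 1 5,7-dihydroxy-4H-chromen-4-one
Product: 2 5,7-bis(methoxymethoxy)-4H-chromen-4-one
Conditions: NaH (2.4 equiv), MOMCl (2.4 equiv), DMF, 0 to 20 °C
Reagents that add atoms: chloromethyl methyl ether, COCCl
Why: Williamson-type O-alkylation of both sodium phenoxides with MOMCl, NaH being needed because the 5-OH is hydrogen-bonded to the carbonyl group; no stereocentre is involved.

**Step 2**
Reactants: 2 5,7-bis(methoxymethoxy)-4H-chromen-4-one; 3 [4-(methoxymethoxy)phenyl]boronic acid
Product: 4 (2R)-5,7-bis(methoxymethoxy)-2-[4-(methoxymethoxy)phenyl]-2,3-dihydro-4H-chromen-4-one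
Conditions: [Rh(OH)(cod)]2 (cat.), MeO-F12-BIPHEP (cat., antipode giving 2R), toluene–H2O, 40 °C
Reagents that add atoms: none
Why: Rhodium-catalysed asymmetric 1,4-addition of an arylboronic acid to an enone (Hayashi–Miyaura reaction), a reaction type established for chromones, in which the aryl–rhodium species adds to C2 on the enantioface chosen by the chiral bisphosphine and so sets the single C2 stereocentre (R), while the neutral aqueous medium protonates the rhodium enolate before the pyranone ring can open.

**Step 3**
Reactants: 5 4-methylpent-3-en-1-ol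
Product: 6 4-methylpent-3-enal
Conditions: TEMPO (cat.), PhI(OAc)2 (1.1 equiv), CH2Cl2, 20 °C; used crude
Reagents that add atoms: none
Why: Oxoammonium (TEMPO) oxidation of a primary alcohol with PhI(OAc)2 as terminal oxidant, mild and non-basic so that the β,γ-unsaturated aldehyde should not move into conjugation.

**Step 4**
Reactants: 4 (2R)-5,7-bis(methoxymethoxy)-2-[4-(methoxymethoxy)phenyl]-2,3-dihydro-4H-chromen-4-one; 6 4-methylpent-3-enal
Product: 8 (2R)-3-(1-hydroxy-4-methylpent-3-en-1-yl)-5,7-bis(methoxymethoxy)-2-[4-(methoxymethoxy)phenyl]-2,3-dihydro-4H-chromen-4-one (diastereomer mixture at C3 and the carbinol carbon), via lithium enolate 7 (not isolated)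
Conditions: LiN(SiMe3)2 (1.05 equiv), THF, −78 °C; then 6 (1.5 equiv), −78 °C; AcOH, −78 °C
Reagents that add atoms: none
Why: Directed aldol addition of a preformed ketone lithium enolate to an aldehyde at −78 °C, where β-elimination of the ring oxygen from enolate 7 should be slow; C2 is untouched and the two new centres need no control because both are removed in step 5.

**Step 5**
Reactants: 8 (2R)-3-(1-hydroxy-4-methylpent-3-en-1-yl)-5,7-bis(methoxymethoxy)-2-[4-(methoxymethoxy)phenyl]-2,3-dihydro-4H-chromen-4-one
Product: 10 (2S,3E)-5,7-bis(methoxymethoxy)-2-[4-(methoxymethoxy)phenyl]-3-(4-methylpent-3-en-1-ylidene)-2,3-dihydro-4H-chromen-4-one, via mesylate 9 (not isolated)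
Conditions: MsCl (1.5 equiv), Et3N (4 equiv), CH2Cl2, −20 to 20 °C
Reagents that add atoms: none
Why: Mesylation of the β-hydroxy ketone followed by E1cB elimination with Et3N should give the conjugated exocyclic enone as the more stable E isomer (chain anti to the carbonyl group), the mesylate being a far better leaving group than the ring oxygen so that the pyranone ring and C2 stay intact (the descriptor changes from R to S only because C3 becomes sp2).

**Step 6**
Reactants: 10 (2S,3E)-5,7-bis(methoxymethoxy)-2-[4-(methoxymethoxy)phenyl]-3-(4-methylpent-3-en-1-ylidene)-2,3-dihydro-4H-chromen-4-one; 11 allyl phenyl sulfone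
Product: 16 [2-hydroxy-4,6-bis(methoxymethoxy)phenyl][(1S,2S,6R)-6-[4-(methoxymethoxy)phenyl]-2-(3-methylbut-2-en-1-yl)-3-(phenylsulfonyl)cyclohex-3-en-1-yl]methanone, via lithiated sulfone 12 (not isolated), via adduct enolate 13 (not isolated), via ring-opened phenoxide 14 (not isolated), via cyclised dilithium enolate 15 (not isolated)
Conditions: 11 (1.1 equiv), LiN(SiMe3)2 (1.1 equiv), THF–DMPU, −78 °C; then 10, −78 to −20 °C; then LiN(SiMe3)2 (1.2 equiv), −20 to 0 °C; AcOH, −78 °C
Reagents that add atoms: none
Why: Proposed new method: the α-carbon of lithiated sulfone 12 adds 1,4 to the exocyclic enone of 10, the chromanone enolate 13 expels the ring oxygen O1 from C2 by E1cB to give the 2-oxidoaryl enone 14 (the known flavanone-to-chalcone opening), the second portion of base regenerates a sulfonyl allyl anion, and its γ-carbon adds to the new enone β-carbon to give the vinyl sulfone enolate 15, which is protonated to 16. The closest known reaction types are the (3+3) α,α′-annulation of 1,3-bis-nucleophiles (ketone enamines, 1,3-bis(sulfonyl)propenes) with Morita–Baylis–Hillman-type 1,3-bis-electrophiles by an SN2′–Michael sequence, the α-1,4 addition of sulfonyl allyl anions to enones and their γ-selective reactions that leave a vinyl sulfone; new here are the ring aryloxide as leaving group and the parent allyl sulfone as three-carbon partner. The cyclohexene closes by a 6-endo-trig Michael addition through the γ-carbon (closure through the α-carbon would give a cyclobutane), and the pyranone ring is opened, not formed. The prenyl-bearing centre (cyclohexene C2) is set in the first addition by the C2 aryl group of 10, which is pseudoaxial because of allylic 1,3-strain with the E-alkylidene chain and blocks one face of the exocyclic alkene; the aryl-bearing centre (C6), lost on ring opening, is re-formed trans to the prenyl group because that group stays pseudoaxial between the sulfonyl- and aroyl-bearing sp2 carbons and a cis aryl group would be 1,3-diaxial to it; the aroyl-bearing centre (C1) is set by protonation of 15 anti to the pseudoaxial prenyl group, which also places the aroyl group equatorial. The step needs α- over γ-attack and 1,4- over 1,2-addition in the first event, which the s-cis exocyclic enone, the hindered electron-rich aryl ketone and the polar cosolvent DMPU should secure, and it needs the first C–C bond to form at −78 °C before any base-induced opening of 10 can erase the C2 information.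

**Step 7**
Reactants: 16 [2-hydroxy-4,6-bis(methoxymethoxy)phenyl][(1S,2S,6R)-6-[4-(methoxymethoxy)phenyl]-2-(3-methylbut-2-en-1-yl)-3-(phenylsulfonyl)cyclohex-3-en-1-yl]methanone
Product: 17 [2-hydroxy-4,6-bis(methoxymethoxy)phenyl][(1R,2S,6R)-6-[4-(methoxymethoxy)phenyl]-3-methyl-2-(3-methylbut-2-en-1-yl)cyclohex-3-en-1-yl]methanone
Conditions: MeMgBr (5 equiv), Ni(acac)2 (5 mol %), THF, 0 to 20 °C; AcOH, 0 °C
Reagents that add atoms: methylmagnesium bromide, C[Mg]Br
Why: Nickel-catalysed cross-coupling of a vinyl sulfone with a Grignard reagent (desulfonylative Kumada-type coupling), in which low-valent nickel inserts into the vinylic C–S bond and methyl replaces the sulfonyl group on the same carbon so that the ring alkene stays in place, while the first equivalents of MeMgBr turn the phenol into its magnesium phenoxide, which together with the two ortho substituents and the two α-branches should protect the aryl ketone from addition; no stereocentre is formed (the C1 descriptor changes from S to R by priority only).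

**Step 8**
Reactants: 17 [2-hydroxy-4,6-bis(methoxymethoxy)phenyl][(1R,2S,6R)-6-[4-(methoxymethoxy)phenyl]-3-methyl-2-(3-methylbut-2-en-1-yl)cyclohex-3-en-1-yl]methanone
Product: 18 (2,4,6-trihydroxyphenyl)[(1R,2S,6R)-6-(4-hydroxyphenyl)-3-methyl-2-(3-methylbut-2-en-1-yl)cyclohex-3-en-1-yl]methanone
Conditions: 3 M aq. HCl, MeOH, 45 °C
Reagents that add atoms: none
Why: Acid-catalysed acetal cleavage of the three MOM ethers (transacetalisation to dimethoxymethane) under conditions mild enough for the two trisubstituted alkenes; no stereocentre is touched.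

**Compound list**
1 | 5,7-dihydroxy-4H-chromen-4-one | O=c1ccoc2cc(O)cc(O)c12 | starting material
2 | 5,7-bis(methoxymethoxy)-4H-chromen-4-one | O=c1ccoc2cc(OCOC)cc(OCOC)c12 | intermediate
3 | [4-(methoxymethoxy)phenyl]boronic acid | COCOc1ccc(B(O)O)cc1 | starting material
4 | (2R)-5,7-bis(methoxymethoxy)-2-[4-(methoxymethoxy)phenyl]-2,3-dihydro-4H-chromen-4-one | O=C1C[C@H](c2ccc(OCOC)cc2)Oc2cc(OCOC)cc(OCOC)c21 | intermediate
5 | 4-methylpent-3-en-1-ol | CC(C)=CCCO | starting material
6 | 4-methylpent-3-enal | CC(C)=CCC=O | intermediate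
7 | lithium (2R)-5,7-bis(methoxymethoxy)-2-[4-(methoxymethoxy)phenyl]-2H-chromen-4-olate (not isolated) | [Li+].[O-]C1=C[C@H](c2ccc(OCOC)cc2)Oc2cc(OCOC)cc(OCOC)c21 | intermediate
8 | (2R)-3-(1-hydroxy-4-methylpent-3-en-1-yl)-5,7-bis(methoxymethoxy)-2-[4-(methoxymethoxy)phenyl]-2,3-dihydro-4H-chromen-4-one (diastereomer mixture at C3 and the carbinol carbon) | O=C1C(C(O)CC=C(C)C)[C@H](c2ccc(OCOC)cc2)Oc2cc(OCOC)cc(OCOC)c21 | intermediate
9 | methanesulfonate of 8 (not isolated) | O=C1C(C(OS(C)(=O)=O)CC=C(C)C)[C@H](c2ccc(OCOC)cc2)Oc2cc(OCOC)cc(OCOC)c21 | intermediate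
10 | (2S,3E)-5,7-bis(methoxymethoxy)-2-[4-(methoxymethoxy)phenyl]-3-(4-methylpent-3-en-1-ylidene)-2,3-dihydro-4H-chromen-4-one | O=C1/C(=C/CC=C(C)C)[C@H](c2ccc(OCOC)cc2)Oc2cc(OCOC)cc(OCOC)c21 | intermediate
11 | allyl phenyl sulfone, (prop-2-en-1-ylsulfonyl)benzene | C=CCS(=O)(=O)c1ccccc1 | starting material
12 | [1-(phenylsulfonyl)prop-2-en-1-yl]lithium (not isolated) | [Li+].[CH-](C=C)S(=O)(=O)c1ccccc1 | intermediate
13 | lithium (2S)-5,7-bis(methoxymethoxy)-2-[4-(methoxymethoxy)phenyl]-3-[(4S)-6-methyl-3-(phenylsulfonyl)hepta-1,5-dien-4-yl]-2H-chromen-4-olate (not isolated; sulfonyl-bearing carbon unassigned) | [Li+].[O-]C1=C([C@H](CC=C(C)C)C(C=C)S(=O)(=O)c2ccccc2)[C@H](c2ccc(OCOC)cc2)Oc2cc(OCOC)cc(OCOC)c21 | intermediate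
14 | lithium 2-{(3S)-2-[4-(methoxymethoxy)benzylidene]-3-(3-methylbut-2-en-1-yl)-4-(phenylsulfonyl)hex-5-enoyl}-3,5-bis(methoxymethoxy)phenolate (not isolated; alkene geometry and sulfonyl-bearing carbon unassigned) | [Li+].[O-]c1cc(OCOC)cc(OCOC)c1C(=O)C(=Cc1ccc(OCOC)cc1)[C@H](CC=C(C)C)C(C=C)S(=O)(=O)c1ccccc1 | intermediate
15 | dilithium phenolate/ketone enolate of 16 (not isolated) | [Li+].[Li+].[O-]c1cc(OCOC)cc(OCOC)c1C([O-])=C1[C@H](CC=C(C)C)C(S(=O)(=O)c2ccccc2)=CC[C@H]1c1ccc(OCOC)cc1 | intermediate
16 | [2-hydroxy-4,6-bis(methoxymethoxy)phenyl][(1S,2S,6R)-6-[4-(methoxymethoxy)phenyl]-2-(3-methylbut-2-en-1-yl)-3-(phenylsulfonyl)cyclohex-3-en-1-yl]methanone | CC(C)=CC[C@@H]1C(S(=O)(=O)c2ccccc2)=CC[C@@H](c2ccc(OCOC)cc2)[C@@H]1C(=O)c1c(O)cc(OCOC)cc1OCOC | intermediate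
17 | [2-hydroxy-4,6-bis(methoxymethoxy)phenyl][(1R,2S,6R)-6-[4-(methoxymethoxy)phenyl]-3-methyl-2-(3-methylbut-2-en-1-yl)cyclohex-3-en-1-yl]methanone | CC(C)=CC[C@@H]1C(C)=CC[C@@H](c2ccc(OCOC)cc2)[C@@H]1C(=O)c1c(O)cc(OCOC)cc1OCOC | intermediate
18 | (2,4,6-trihydroxyphenyl)[(1R,2S,6R)-6-(4-hydroxyphenyl)-3-methyl-2-(3-methylbut-2-en-1-yl)cyclohex-3-en-1-yl]methanone | CC(C)=CC[C@@H]1C(C)=CC[C@@H](c2ccc(O)cc2)[C@@H]1C(=O)c1c(O)cc(O)cc1O | target

**Step count**
Total steps: 8. Longest linear sequence: 7 steps (1, 2, 4, 5, 6, 7, 8); step 3 is a one-step side branch.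

**Steps most likely to fail**

Step 6 (Proposed new method). The sulfonyl allyl anion may add through its γ-carbon or to the carbonyl group, which would give a constitutional isomer or no annulation. γ-Deprotonation of 10, with ring opening or isomerisation to the 3-alkylflavone, may precede the first C–C bond formation and erase the C2 information, lowering enantiomeric purity. Ring closure onto the electron-rich 2-oxidoaryl enone may be slow, and protonation of 15 may occur from the wrong face. The fallback uses known chemistry, sets out from 4 and returns at 17. Compound 4 is opened with KOH in aqueous EtOH (retro-oxa-Michael) to the 2′-hydroxychalcone (E)-1-[2-hydroxy-4,6-bis(methoxymethoxy)phenyl]-3-[4-(methoxymethoxy)phenyl]prop-2-en-1-one F1. F1 is then combined with commercial (E)-β-ocimene in an endo-selective Diels–Alder reaction promoted by a chiral VANOL–borate complex (from VANOL, BH3·THF and AcOH, antipode chosen for the 1R,2S,6R adduct), the free 2′-hydroxyl group binding boron. This should give 17 directly, and step 8 follows.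

Step 7. The Grignard reagent may deprotonate the vinyl sulfone at its γ-positions instead of entering the catalytic cycle. Oxidative addition at the α-branched, hindered vinyl sulfone may be sluggish, and slow 1,2-addition to the ketone or enolisation with epimerisation at C1 may compete. The fallback sets out from 16 and returns at 17. Radical stannyldesulfonylation of 16 with Bu3SnH and AIBN in toluene at 90 °C should give the vinylstannane [2-hydroxy-4,6-bis(methoxymethoxy)phenyl][(1S,2S,6R)-6-[4-(methoxymethoxy)phenyl]-2-(3-methylbut-2-en-1-yl)-3-(tributylstannyl)cyclohex-3-en-1-yl]methanone F2. Iododestannylation with I2 in CH2Cl2 at 0 °C should give the vinyl iodide [2-hydroxy-4,6-bis(methoxymethoxy)phenyl][(1S,2S,6R)-3-iodo-6-[4-(methoxymethoxy)phenyl]-2-(3-methylbut-2-en-1-yl)cyclohex-3-en-1-yl]methanone F3. Suzuki–Miyaura methylation of F3 with trimethylboroxine, Pd(dppf)Cl2 and K2CO3 in aqueous dioxane should then give 17.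

Step 4. The lithium enolate 7 may lose the ring oxygen by β-elimination (ring opening to the chalcone and loss of the C2 configuration). The enolate may also deprotonate the β,γ-unsaturated aldehyde, leading to its isomerisation and self-condensation. The fallback sets out from 4 and returns at 8. Soft enolisation of 4 with TMSOTf and Et3N in CH2Cl2 at 0 °C should give the silyl enol ether (2R)-5,7-bis(methoxymethoxy)-2-[4-(methoxymethoxy)phenyl]-4-[(trimethylsilyl)oxy]-2H-chromene F4. A Mukaiyama aldol addition of F4 to 6 with BF3·OEt2 in CH2Cl2 at −78 °C should then give 8 without any metal enolate.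

**Further compounds**
F1 | step 6 | (E)-1-[2-hydroxy-4,6-bis(methoxymethoxy)phenyl]-3-[4-(methoxymethoxy)phenyl]prop-2-en-1-one | COCOc1ccc(/C=C/C(=O)c2c(O)cc(OCOC)cc2OCOC)cc1
F2 | step 7 | [2-hydroxy-4,6-bis(methoxymethoxy)phenyl][(1S,2S,6R)-6-[4-(methoxymethoxy)phenyl]-2-(3-methylbut-2-en-1-yl)-3-(tributylstannyl)cyclohex-3-en-1-yl]methanone | CC(C)=CC[C@@H]1C([Sn](CCCC)(CCCC)CCCC)=CC[C@@H](c2ccc(OCOC)cc2)[C@@H]1C(=O)c1c(O)cc(OCOC)cc1OCOC
F3 | step 7 | [2-hydroxy-4,6-bis(methoxymethoxy)phenyl][(1S,2S,6R)-3-iodo-6-[4-(methoxymethoxy)phenyl]-2-(3-methylbut-2-en-1-yl)cyclohex-3-en-1-yl]methanone | CC(C)=CC[C@@H]1C(I)=CC[C@@H](c2ccc(OCOC)cc2)[C@@H]1C(=O)c1c(O)cc(OCOC)cc1OCOC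
F4 | step 4 | (2R)-5,7-bis(methoxymethoxy)-2-[4-(methoxymethoxy)phenyl]-4-[(trimethylsilyl)oxy]-2H-chromene | C[Si](C)(C)OC1=C[C@H](c2ccc(OCOC)cc2)Oc2cc(OCOC)cc(OCOC)c21
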